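The bicyclo[3.3.1]nonane (C9 bridging carbonyl; bridgeheads C1, next to quaternary C8, and C5) is opened at C1–C9 and C3–C4. This gives an open chain in which quaternary C5 carries a formyl group (future C9, one oxidation level low) and a methyl ester (future C4), while C1 is the γ-carbon of an aroyl β-diketone (C2, C3). One cascade, dianion aldol C1→C9 then Claisen acylation C3→C4, closes ring B (C1, C8, C7, C6, C5, C9) and ring A (C1–C5, C9) and creates both bridgeheads. It exploits the 1,3-bis-nucleophile C1/C3 around the C2 ketone and the 1,3-bis-electrophile C9/C4 on C5. C7/C8 come from an ester-enolate Claisen rearrangement, C5 from a desymmetrised malonate.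

Key step: step 16

Remark: locants C1–C9 are those of the final bicycle and are kept for the open-chain precursors; prenyl = 3-methylbut-2-en-1-yl, homoprenyl = 4-methylpent-3-en-1-yl, Ar = 3,4-bis(triisopropylsilyloxy)phenyl.
Assumption: the (R,R)-diazaborolidine of step 2 is taken as the enantiomer that delivers the (2R,3S) acid; if the sense of induction is the opposite one, its (S,S) enantiomer is used.

Step 1
Reactants: 1 5-methylhex-4-enoic acid; 2 geraniol
Product: 3 geranyl 5-methylhex-4-enoate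
Conditions: DCC, 4-(dimethylamino)pyridine (cat.), CH2Cl2, 0 °C to rt
Reagents that add atoms: none
Why: Steglich esterification of the acid with the primary allylic alcohol leaves the E-alkene untouched, so the alkene geometry that step 2 translates into the C7/C8 relationship is secured; no stereocentre is formed.

Step 2
Reactants: 3 geranyl 5-methylhex-4-enoate
Product: 5 (2R,3S)-3-ethenyl-3,7-dimethyl-2-(3-methylbut-2-en-1-yl)oct-6-enoic acid, via boron ketene acetal 4 (not isolated)
Conditions: (R,R)-2-bromo-4,5-diphenyl-1,3-bis[3,5-bis(trifluoromethyl)phenylsulfonyl]-1,3,2-diazaborolidine (1.1 equiv), i-Pr2NEt, CH2Cl2, −78 °C, then −20 to 4 °C; aqueous work-up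
Reagents that add atoms: none
Why: Ireland–Claisen-type [3,3] rearrangement of the Z(O)-boron ketene acetal through a chair transition state: the E-geranyl geometry (homoprenyl equatorial, methyl axial) and the equatorial α-prenyl group fix the relative configuration of C7 and C8, and the C2-symmetric diazaborolidine on boron selects the enolate face and thus the absolute configuration of both centres.

Step 3
Reactants: 5 (2R,3S)-3-ethenyl-3,7-dimethyl-2-(3-methylbut-2-en-1-yl)oct-6-enoic acid
Product: 6 (2R,3S)-3-ethenyl-3,7-dimethyl-2-(3-methylbut-2-en-1-yl)oct-6-en-1-ol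
Conditions: LiAlH4, THF, 0 °C to rt
Reagents that add atoms: none
Why: LiAlH4 reduction of the carboxylic acid to the primary alcohol (C6) does not touch isolated alkenes, and C7 cannot epimerise because the acid is reduced as its carboxylate.

Step 4
Reactants: 6 (2R,3S)-3-ethenyl-3,7-dimethyl-2-(3-methylbut-2-en-1-yl)oct-6-en-1-ol; 7 dimethyl malonate
Product: 9 dimethyl 2-[(2S,3S)-3-ethenyl-3,7-dimethyl-2-(3-methylbut-2-en-1-yl)oct-6-en-1-yl]propanedioate, via triflate 8 (not isolated)
Conditions: Tf2O, 2,6-lutidine, CH2Cl2, −78 °C; then NaCH(CO2Me)2 (from 7 and NaH, 3 equiv), THF, −40 °C to rt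
Reagents that add atoms: none
Why: SN2 alkylation of sodium dimethyl malonate by a primary triflate, chosen because C6 is β-branched and next to a quaternary carbon, forms C5–C6 without involving the C7 stereocentre.

Step 5
Reactants: 9 dimethyl 2-[(2S,3S)-3-ethenyl-3,7-dimethyl-2-(3-methylbut-2-en-1-yl)oct-6-en-1-yl]propanedioate; 10 prenyl bromide (1-bromo-3-methylbut-2-ene)
Product: 11 dimethyl 2-[(2S,3S)-3-ethenyl-3,7-dimethyl-2-(3-methylbut-2-en-1-yl)oct-6-en-1-yl]-2-(3-methylbut-2-en-1-yl)propanedioate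
Conditions: NaH, THF–DMF, 0 °C; then 10, rt
Reagents that add atoms: none
Why: The second malonate alkylation (SN2 at the primary carbon of the allylic bromide) makes C5 quaternary; C5 is not yet stereogenic because its two ester groups are identical.

Step 6
Reactants: 11 dimethyl 2-[(2S,3S)-3-ethenyl-3,7-dimethyl-2-(3-methylbut-2-en-1-yl)oct-6-en-1-yl]-2-(3-methylbut-2-en-1-yl)propanedioate
Product: 13 methyl (2R,4S,5S)-5-ethenyl-2-(hydroxymethyl)-5,9-dimethyl-2,4-bis(3-methylbut-2-en-1-yl)dec-8-enoate, via silyl ether 12 (not isolated)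
Conditions: ZnEt2 (10 mol%), chiral pipecolinol-derived tetradentate bis(amino alcohol)phenol ligand (5 mol%, the enantiomer that gives 2R), HSiMe(OMe)2 (2.2 equiv), THF, 0 °C to rt; then K2CO3, MeOH, 0 °C
Reagents that add atoms: none
Why: Zinc hydride-catalysed desymmetrising hydrosilylation of a disubstituted malonate reduces one of the two diastereotopic ester groups to the carbinol; the chiral dinuclear zinc catalyst tells the ester groups apart through the size difference between prenyl and the branched C6 chain and so sets C5 under catalyst control, and the silyl ether formed resists a second reduction.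

Step 7
Reactants: 13 methyl (2R,4S,5S)-5-ethenyl-2-(hydroxymethyl)-5,9-dimethyl-2,4-bis(3-methylbut-2-en-1-yl)dec-8-enoate
Product: 14 methyl (2R,4S,5S)-5-ethenyl-5,9-dimethyl-2,4-bis(3-methylbut-2-en-1-yl)-2-[(triethylsilyloxy)methyl]dec-8-enoate
Conditions: Et3SiCl, imidazole, CH2Cl2, 0 °C
Reagents that add atoms: chlorotriethylsilane, CC[Si](Cl)(CC)CC
Why: Silylation of the primary neopentyl alcohol masks the future C9 oxygen through the hydroboration, oxidation and enolate steps and is later cleaved selectively beside aryl silyl ethers; no stereocentre is touched.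

Step 8
Reactants: 14 methyl (2R,4S,5S)-5-ethenyl-5,9-dimethyl-2,4-bis(3-methylbut-2-en-1-yl)-2-[(triethylsilyloxy)methyl]dec-8-enoate
Product: 16 methyl (2R,4S,5S)-5-(2-hydroxyethyl)-5,9-dimethyl-2,4-bis(3-methylbut-2-en-1-yl)-2-[(triethylsilyloxy)methyl]dec-8-enoate, via alkylborane 15 (not isolated)
Conditions: 9-BBN, THF, 0 °C to rt; then 30% H2O2, aq. NaOAc, 0 °C
Reagents that add atoms: hydrogen peroxide, OO
Why: Hydroboration–oxidation: 9-BBN adds only to the monosubstituted alkene with boron at the terminal carbon (the trisubstituted alkenes and the ester are much slower), and buffered peroxide oxidation with retention gives the C2 primary alcohol; no stereocentre is formed.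

Step 9
Reactants: 16 methyl (2R,4S,5S)-5-(2-hydroxyethyl)-5,9-dimethyl-2,4-bis(3-methylbut-2-en-1-yl)-2-[(triethylsilyloxy)methyl]dec-8-enoate
Product: 17 methyl (2R,4S,5S)-5,9-dimethyl-2,4-bis(3-methylbut-2-en-1-yl)-5-(2-oxoethyl)-2-[(triethylsilyloxy)methyl]dec-8-enoate
Conditions: Dess–Martin periodinane, NaHCO3, CH2Cl2, 0 °C to rt
Reagents that add atoms: none
Why: Dess–Martin oxidation gives the C2 aldehyde under buffered conditions that leave the silyl ether, the ester, the alkenes and all stereocentres intact.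

Step 10
Reactants: 18 1-(3,4-dihydroxyphenyl)ethanone
Product: 19 1-[3,4-bis(triisopropylsilyloxy)phenyl]ethanone
Conditions: i-Pr3SiCl, imidazole, DMF, rt
Reagents that add atoms: chlorotri(propan-2-yl)silane, CC(C)[Si](Cl)(C(C)C)C(C)C
Why: Silylation of both phenols gives aryl triisopropylsilyl ethers that withstand lithium amides, alkoxide and mild acid and are removed by fluoride at the end.

Step 11
Reactants: 17 methyl (2R,4S,5S)-5,9-dimethyl-2,4-bis(3-methylbut-2-en-1-yl)-5-(2-oxoethyl)-2-[(triethylsilyloxy)methyl]dec-8-enoate; 19 1-[3,4-bis(triisopropylsilyloxy)phenyl]ethanone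
Product: 20 β-hydroxy ketone: methyl (2R,4S,5S)-5-[4-Ar-2-hydroxy-4-oxobutyl]-5,9-dimethyl-2,4-bis(3-methylbut-2-en-1-yl)-2-[(triethylsilyloxy)methyl]dec-8-enoate (carbinol carbon as both epimers)
Conditions: LiN(i-Pr)2, THF, −78 °C (19); then 17, −78 °C; aq. NH4Cl
Reagents that add atoms: none
Why: Aldol addition of the kinetic lithium enolate of the methyl ketone to the unhindered aldehyde forms C2–C3, the hindered ester on quaternary C5 being inert at −78 °C; the new carbinol centre forms as both epimers and is erased in step 12.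

Step 12
Reactants: 20 β-hydroxy ketone
Product: 21 β-diketone: methyl (2R,4S,5S)-5-[4-Ar-2,4-dioxobutyl]-5,9-dimethyl-2,4-bis(3-methylbut-2-en-1-yl)-2-[(triethylsilyloxy)methyl]dec-8-enoate (enol form)
Conditions: Dess–Martin periodinane, NaHCO3, CH2Cl2, rt
Reagents that add atoms: none
Why: Dess–Martin oxidation of the β-hydroxy ketone gives the enolised β-diketone and removes the stereo-random carbinol centre.

Step 13
Reactants: 21 β-diketone; 10 prenyl bromide
Product: 22 C1-prenylated diketo ester (21 with a prenyl group on the carbon between C8 and the diketone; C5 R, C7 S, C8 R; C1 as both epimers)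
Conditions: LiN(i-Pr)2 (2.2 equiv), THF, −78 to −20 °C; then 10, −78 °C; AcOH
Reagents that add atoms: none
Why: γ-Alkylation of the β-diketone dianion: the second deprotonation can only occur at C1 because the aryl ketone has no α-hydrogen, and the more basic terminal carbanion is alkylated by the allylic bromide at its primary carbon at low temperature; C1 forms as both epimers, which is harmless because it is re-enolised in step 16.

Step 14
Reactants: 22 C1-prenylated diketo ester
Product: 23 hydroxy diketo ester (22 with free CH2OH on C5)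
Conditions: pyridinium p-toluenesulfonate (cat.), MeOH, rt
Reagents that add atoms: none
Why: Acid-catalysed methanolysis cleaves the primary alkyl triethylsilyl ether much faster than the aryl triisopropylsilyl ethers and is too mild to affect the prenyl alkenes or C5.

Step 15
Reactants: 23 hydroxy diketo ester
Product: 24 formyl diketo ester (23 with CHO on C5; C5 R, C7 S, C8 R; C1 as both epimers)
Conditions: Dess–Martin periodinane, NaHCO3, CH2Cl2, 0 °C to rt
Reagents that add atoms: none
Why: Dess–Martin oxidation of the neopentyl alcohol gives the non-enolisable formyl ester; C5 is quaternary and cannot epimerise.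

Step 16
Reactants: 24 formyl diketo ester
Product: 26 (1S,5R,7S,8R)-3-[3,4-bis(triisopropylsilyloxy)benzoyl]-4,9-dihydroxy-8-methyl-1,5,7-tris(3-methylbut-2-en-1-yl)-8-(4-methylpent-3-en-1-yl)bicyclo[3.3.1]non-3-en-2-one (C9 carbinol as both epimers), via monocyclic aldolate 25 (not isolated)
Conditions: lithium 2,2,6,6-tetramethylpiperidide (2.3 equiv), THF (0.01 M), −78 °C to rt, then 45 °C; aq. NH4Cl
Reagents that add atoms: none
Why: Double deprotonation gives the β-diketone dianion, whose terminal carbon C1 adds to the non-enolisable C9 aldehyde (intramolecular aldol) and whose remaining diketonate carbon C3 then attacks the C4 methyl ester with loss of methoxide (Claisen condensation), the triketone enolate of 26 being the thermodynamic sink. The closest known reaction types are the aldol and Claisen cyclisations of β-diketone dianions and the Dieckmann closure of all-cis 2-acyl-6-alkoxycarbonyl cyclohexanones to bicyclo[3.3.1]nonane-2,4,9-triones. Ring B closes 6-exo-trig at the formyl carbon and ring A 6-exo-trig at the ester carbon, ring B passing through a boat so that the C2–C3–C4 bridge lies syn to the C7 prenyl group. C1 is controlled by the preset C5: the aldol step is reversible, only the aldolate with C2 cis to the C4 ester can cyclise and the bicyclic frame ties C1 to C5, while C9 forms as both epimers and is erased in step 17. The step needs chemoselectivity (C1 to C9, C3 to C4) and closure on the face syn to the C7 prenyl; both rest on the aldehyde/ester pair on the configured quaternary C5, since the C1 carbanion adds fastest to the aldehyde, the stabilised C3 anion cannot trap an aldehyde irreversibly, and the C5 configuration places the ester on the C7-prenyl side of ring B.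

Step 17
Reactants: 26 bicyclic C9 carbinol
Product: 27 (1S,5S,7S,8R)-3-[3,4-bis(triisopropylsilyloxy)benzoyl]-4-hydroxy-8-methyl-1,5,7-tris(3-methylbut-2-en-1-yl)-8-(4-methylpent-3-en-1-yl)bicyclo[3.3.1]non-3-ene-2,9-dione
Conditions: Dess–Martin periodinane, NaHCO3, CH2Cl2, rt
Reagents that add atoms: none
Why: Dess–Martin oxidation of the bridging secondary alcohol gives the C9 ketone and removes the only undefined stereocentre; C3 of the enolised triketone bears no hydrogen and the aryl silyl ethers are inert.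

Step 18
Reactants: 27 bis-silylated trione
Product: 28 (1S,5S,7S,8R)-3-(3,4-dihydroxybenzoyl)-4-hydroxy-8-methyl-1,5,7-tris(3-methylbut-2-en-1-yl)-8-(4-methylpent-3-en-1-yl)bicyclo[3.3.1]non-3-ene-2,9-dione
Conditions: Bu4NF, AcOH, THF, 0 °C
Reagents that add atoms: none
Why: Fluoride-mediated cleavage of the two aryl silyl ethers, buffered with acetic acid so that the catechol and the enolised triketone are not exposed to base, frees the target without touching any stereocentre.

Compound list

1 | 5-methylhex-4-enoic acid | CC(C)=CCCC(=O)O | starting material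
2 | geraniol, (2E)-3,7-dimethylocta-2,6-dien-1-ol | CC(C)=CCC/C(C)=C/CO | starting material
3 | geranyl 5-methylhex-4-enoate | CC(C)=CCCC(=O)OC/C=C(\C)CCC=C(C)C | intermediate
4 | boron ketene acetal of 3, Z(O) geometry, boron in the (R,R)-diazaborolidine (not isolated) | CC(C)=CC/C=C(\OB1N(S(=O)(=O)c2cc(cc(c2)C(F)(F)F)C(F)(F)F)[C@H](c2ccccc2)[C@@H](c2ccccc2)N1S(=O)(=O)c1cc(cc(c1)C(F)(F)F)C(F)(F)F)OC/C=C(\C)CCC=C(C)C | intermediate
5 | (2R,3S)-3-ethenyl-3,7-dimethyl-2-(3-methylbut-2-en-1-yl)oct-6-enoic acid | CC(C)=CCC[C@](C=C)(C)[C@@H](CC=C(C)C)C(=O)O | intermediate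
6 | (2R,3S)-3-ethenyl-3,7-dimethyl-2-(3-methylbut-2-en-1-yl)oct-6-en-1-ol | CC(C)=CCC[C@](C=C)(C)[C@@H](CC=C(C)C)CO | intermediate
7 | dimethyl malonate | COC(=O)CC(=O)OC | starting material
8 | trifluoromethanesulfonate of 6 (not isolated) | CC(C)=CCC[C@](C=C)(C)[C@@H](CC=C(C)C)COS(=O)(=O)C(F)(F)F | intermediate
9 | dimethyl 2-[(2S,3S)-3-ethenyl-3,7-dimethyl-2-(3-methylbut-2-en-1-yl)oct-6-en-1-yl]propanedioate | CC(C)=CCC[C@](C=C)(C)[C@@H](CC=C(C)C)CC(C(=O)OC)C(=O)OC | intermediate
10 | prenyl bromide, 1-bromo-3-methylbut-2-ene | CC(C)=CCBr | starting material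
11 | dimethyl 2-[(2S,3S)-3-ethenyl-3,7-dimethyl-2-(3-methylbut-2-en-1-yl)oct-6-en-1-yl]-2-(3-methylbut-2-en-1-yl)propanedioate | CC(C)=CCC[C@](C=C)(C)[C@@H](CC=C(C)C)CC(CC=C(C)C)(C(=O)OC)C(=O)OC | intermediate
12 | dimethoxy(methyl)silyl ether of 13 (not isolated) | CC(C)=CCC[C@](C=C)(C)[C@@H](CC=C(C)C)C[C@](CC=C(C)C)(CO[Si](C)(OC)OC)C(=O)OC | intermediate
13 | methyl (2R,4S,5S)-5-ethenyl-2-(hydroxymethyl)-5,9-dimethyl-2,4-bis(3-methylbut-2-en-1-yl)dec-8-enoate | CC(C)=CCC[C@](C=C)(C)[C@@H](CC=C(C)C)C[C@](CC=C(C)C)(CO)C(=O)OC | intermediate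
14 | methyl (2R,4S,5S)-5-ethenyl-5,9-dimethyl-2,4-bis(3-methylbut-2-en-1-yl)-2-[(triethylsilyloxy)methyl]dec-8-enoate | CC(C)=CCC[C@](C=C)(C)[C@@H](CC=C(C)C)C[C@](CC=C(C)C)(CO[Si](CC)(CC)CC)C(=O)OC | intermediate
15 | B-alkyl-9-borabicyclo[3.3.1]nonane from 14, boron on the terminal carbon of the former vinyl group (not isolated) | CC(C)=CCC[C@](CCB1C2CCCC1CCC2)(C)[C@@H](CC=C(C)C)C[C@](CC=C(C)C)(CO[Si](CC)(CC)CC)C(=O)OC | intermediate
16 | methyl (2R,4S,5S)-5-(2-hydroxyethyl)-5,9-dimethyl-2,4-bis(3-methylbut-2-en-1-yl)-2-[(triethylsilyloxy)methyl]dec-8-enoate | CC(C)=CCC[C@](CCO)(C)[C@@H](CC=C(C)C)C[C@](CC=C(C)C)(CO[Si](CC)(CC)CC)C(=O)OC | intermediate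
17 | methyl (2R,4S,5S)-5,9-dimethyl-2,4-bis(3-methylbut-2-en-1-yl)-5-(2-oxoethyl)-2-[(triethylsilyloxy)methyl]dec-8-enoate | CC(C)=CCC[C@](CC=O)(C)[C@@H](CC=C(C)C)C[C@](CC=C(C)C)(CO[Si](CC)(CC)CC)C(=O)OC | intermediate
18 | 1-(3,4-dihydroxyphenyl)ethanone | CC(=O)c1ccc(O)c(O)c1 | starting material
19 | 1-[3,4-bis(triisopropylsilyloxy)phenyl]ethanone | CC(=O)c1ccc(O[Si](C(C)C)(C(C)C)C(C)C)c(O[Si](C(C)C)(C(C)C)C(C)C)c1 | intermediate
20 | β-hydroxy ketone, 17 extended at the aldehyde carbon to CH(OH)CH2C(=O)Ar (carbinol as both epimers) | CC(C)=CCC[C@](CC(O)CC(=O)c1ccc(O[Si](C(C)C)(C(C)C)C(C)C)c(O[Si](C(C)C)(C(C)C)C(C)C)c1)(C)[C@@H](CC=C(C)C)C[C@](CC=C(C)C)(CO[Si](CC)(CC)CC)C(=O)OC | intermediate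
21 | β-diketone, CH2C(=O)CH2C(=O)Ar on C8 | CC(C)=CCC[C@](CC(=O)CC(=O)c1ccc(O[Si](C(C)C)(C(C)C)C(C)C)c(O[Si](C(C)C)(C(C)C)C(C)C)c1)(C)[C@@H](CC=C(C)C)C[C@](CC=C(C)C)(CO[Si](CC)(CC)CC)C(=O)OC | intermediate
22 | C1-prenylated diketo ester (C5 R, C7 S, C8 R; C1 both epimers) | CC(C)=CCC[C@](C(CC=C(C)C)C(=O)CC(=O)c1ccc(O[Si](C(C)C)(C(C)C)C(C)C)c(O[Si](C(C)C)(C(C)C)C(C)C)c1)(C)[C@@H](CC=C(C)C)C[C@](CC=C(C)C)(CO[Si](CC)(CC)CC)C(=O)OC | intermediate
23 | hydroxy diketo ester, free CH2OH on C5 | CC(C)=CCC[C@](C(CC=C(C)C)C(=O)CC(=O)c1ccc(O[Si](C(C)C)(C(C)C)C(C)C)c(O[Si](C(C)C)(C(C)C)C(C)C)c1)(C)[C@@H](CC=C(C)C)C[C@](CC=C(C)C)(CO)C(=O)OC | intermediate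
24 | formyl diketo ester, CHO and CO2Me on C5 (C5 R, C7 S, C8 R; C1 both epimers) | CC(C)=CCC[C@](C(CC=C(C)C)C(=O)CC(=O)c1ccc(O[Si](C(C)C)(C(C)C)C(C)C)c(O[Si](C(C)C)(C(C)C)C(C)C)c1)(C)[C@@H](CC=C(C)C)C[C@](CC=C(C)C)(C=O)C(=O)OC | intermediate
25 | monocyclic aldolate (drawn as the neutral aldol; present as its dilithium salt), ring B closed, C2 acyl on C1 and CO2Me on C5 both cis to the C7 prenyl, C9 carbinol both epimers (not isolated) | CC(C)=CCC[C@]1(C)[C@@H](CC=C(C)C)C[C@@](CC=C(C)C)(C(=O)OC)C(O)[C@@]1(CC=C(C)C)C(=O)CC(=O)c1ccc(O[Si](C(C)C)(C(C)C)C(C)C)c(O[Si](C(C)C)(C(C)C)C(C)C)c1 | intermediate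
26 | (1S,5R,7S,8R)-3-[3,4-bis(triisopropylsilyloxy)benzoyl]-4,9-dihydroxy-8-methyl-1,5,7-tris(3-methylbut-2-en-1-yl)-8-(4-methylpent-3-en-1-yl)bicyclo[3.3.1]non-3-en-2-one (C9 both epimers) | CC(C)=CCC[C@]1(C)[C@@H](CC=C(C)C)C[C@]2(CC=C(C)C)C(O)[C@@]1(CC=C(C)C)C(=O)C(C(=O)c1ccc(O[Si](C(C)C)(C(C)C)C(C)C)c(O[Si](C(C)C)(C(C)C)C(C)C)c1)=C2O | intermediate
27 | (1S,5S,7S,8R)-3-[3,4-bis(triisopropylsilyloxy)benzoyl]-4-hydroxy-8-methyl-1,5,7-tris(3-methylbut-2-en-1-yl)-8-(4-methylpent-3-en-1-yl)bicyclo[3.3.1]non-3-ene-2,9-dione | CC(C)=CCC[C@]1(C)[C@@H](CC=C(C)C)C[C@]2(CC=C(C)C)C(=O)[C@@]1(CC=C(C)C)C(=O)C(C(=O)c1ccc(O[Si](C(C)C)(C(C)C)C(C)C)c(O[Si](C(C)C)(C(C)C)C(C)C)c1)=C2O | intermediate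
28 | (1S,5S,7S,8R)-3-(3,4-dihydroxybenzoyl)-4-hydroxy-8-methyl-1,5,7-tris(3-methylbut-2-en-1-yl)-8-(4-methylpent-3-en-1-yl)bicyclo[3.3.1]non-3-ene-2,9-dione | CC(C)=CCC[C@]1(C)[C@@H](CC=C(C)C)C[C@]2(CC=C(C)C)C(=O)[C@@]1(CC=C(C)C)C(=O)C(C(=O)c1ccc(O)c(O)c1)=C2O | target

Total step count: 18
Longest linear sequence: 17 steps (steps 1–9 and 11–18; step 10 is a side branch)

Steps most likely to fail

Step 16. Process at risk: the reversible aldol may hold too little of the aldolate with C2 cis to the ester, so that slower irreversible events (attack of the C1 carbanion on the ester, or loss of the formyl group through attack of the liberated methoxide) overtake the boat-type Claisen closure. Fallback (the two rings are closed in separate operations by known reactions): starting from 24, TMSOTf and Et3N in CH2Cl2 (−78 to 0 °C) convert the diketone into its 1,3-bis(trimethylsilyloxy)diene F1, whose terminal carbon C1 adds in the same flask to the silyl triflate-activated aldehyde (intramolecular vinylogous Mukaiyama aldol); mildly acidic work-up gives the monocyclic aldol F2 as a mixture at C1 and C9. Dess–Martin oxidation of the C9 carbinol and chromatographic removal of the C1 epimer give the all-cis 2-acyl-6-methoxycarbonyl cyclohexanone F3, and KOt-Bu in THF closes ring A by Dieckmann condensation, which comes back to the route at 27.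

Step 6. Process at risk: poor discrimination between the two diastereotopic ester groups when the chiral catalyst and the C7/C8 stereocentres are mismatched, or over-reduction to the diol. Fallback (separation instead of catalyst control): starting from 11, LiAlH(Ot-Bu)3 in THF reduces one ester group without selectivity and gives 13 together with its C5 epimer F4; the two diastereomers are separated by chromatography, and the fallback comes back to the route at 13.

Step 13. Process at risk: the C1 carbanion of the dianion may add to the ester on C5 (premature ring closure) before it is alkylated, or alkylation may take place at C3 or at oxygen. Fallback (the prenyl group is put on C1 before the diketone exists): starting from 17, cyclohexylamine and MgSO4 give the imine F5; LiN(i-Pr)2 at −78 °C and 10 give the C-prenylated imine F6 (alkylation of a metalated imine), which aqueous oxalic acid hydrolyses to the α-prenyl aldehyde F7; aldol addition of the lithium enolate of 19 gives the β-hydroxy ketone F8, and Dess–Martin oxidation comes back to the route at 22.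

Further compounds

F1 | step 16 | 1,3-bis(trimethylsilyloxy)diene of 24 (not isolated) | CC(C)=CCC[C@](C(CC=C(C)C)=C(O[Si](C)(C)C)C=C(O[Si](C)(C)C)c1ccc(O[Si](C(C)C)(C(C)C)C(C)C)c(O[Si](C(C)C)(C(C)C)C(C)C)c1)(C)[C@@H](CC=C(C)C)C[C@](CC=C(C)C)(C=O)C(=O)OC
F2 | step 16 | monocyclic aldol, ring B closed, mixture at C1 and C9 | CC(C)=CCC[C@]1(C)[C@@H](CC=C(C)C)C[C@@](CC=C(C)C)(C(=O)OC)C(O)C1(CC=C(C)C)C(=O)CC(=O)c1ccc(O[Si](C(C)C)(C(C)C)C(C)C)c(O[Si](C(C)C)(C(C)C)C(C)C)c1
F3 | step 16 | all-cis 2-acyl-6-methoxycarbonyl cyclohexanone (C9 ketone, C2 acyl cis to the ester and to the C7 prenyl) | CC(C)=CCC[C@]1(C)[C@@H](CC=C(C)C)C[C@@](CC=C(C)C)(C(=O)OC)C(=O)[C@@]1(CC=C(C)C)C(=O)CC(=O)c1ccc(O[Si](C(C)C)(C(C)C)C(C)C)c(O[Si](C(C)C)(C(C)C)C(C)C)c1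
F4 | step 6 | C5 epimer of 13, methyl (2S,4S,5S)-5-ethenyl-2-(hydroxymethyl)-5,9-dimethyl-2,4-bis(3-methylbut-2-en-1-yl)dec-8-enoate | CC(C)=CCC[C@](C=C)(C)[C@@H](CC=C(C)C)C[C@@](CC=C(C)C)(CO)C(=O)OC
F5 | step 13 | N-cyclohexyl imine of 17 | CC(C)=CCC[C@](CC=NC1CCCCC1)(C)[C@@H](CC=C(C)C)C[C@](CC=C(C)C)(CO[Si](CC)(CC)CC)C(=O)OC
F6 | step 13 | C1-prenylated N-cyclohexyl imine (C1 both epimers, not isolated) | CC(C)=CCC[C@](C(CC=C(C)C)C=NC1CCCCC1)(C)[C@@H](CC=C(C)C)C[C@](CC=C(C)C)(CO[Si](CC)(CC)CC)C(=O)OC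
F7 | step 13 | α-prenyl aldehyde, 17 with a prenyl group on C1 (both epimers) | CC(C)=CCC[C@](C(CC=C(C)C)C=O)(C)[C@@H](CC=C(C)C)C[C@](CC=C(C)C)(CO[Si](CC)(CC)CC)C(=O)OC
F8 | step 13 | β-hydroxy ketone from F7 and the enolate of 19 (C1 and carbinol carbon as mixtures) | CC(C)=CCC[C@](C(CC=C(C)C)C(O)CC(=O)c1ccc(O[Si](C(C)C)(C(C)C)C(C)C)c(O[Si](C(C)C)(C(C)C)C(C)C)c1)(C)[C@@H](CC=C(C)C)C[C@](CC=C(C)C)(CO[Si](CC)(CC)CC)C(=O)OC
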